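The earlier runs and the new flask are calculated with constants of no real substance, noise included.

Early in the runs below, product rises while solid substrate goes into a solution of partner that also holds a protic impurity.

| flask | solid substrate | partner | protic impurity | remark | time |
|---|---|---|---|---|---|
| Wednesday's | 0.30 M | 0.23 M | 0.060 M | run made earlier |  |
| Friday's | 0.30 M | 0.34 M | 0.060 M | run made earlier |  |
| Sunday's | 0.60 M | 0.45 M | 0.060 M | run made earlier |  |
| flask | 0.30 M | 0.450 M | 0.0600 M |  | 1.0 h |

| run | time / min | product / % | solid substrate / % |
|---|---|---|---|
| Wednesday's | 8.00 | 13.5 | 55.4 |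
| Wednesday's | 15.0 | 23.3 | 45.5 |
| Wednesday's | 20.0 | 29.1 | 38.8 |
| Wednesday's | 30.0 | 38.7 | 29.7 |
| Wednesday's | 40.0 | 43.8 | 24.8 |
| Friday's | 3.00 | 6.8 | 63.4 |
| Friday's | 5.00 | 12.6 | 57.2 |
| Friday's | 10.0 | 24.8 | 44.1 |
| Friday's | 20.0 | 46.1 | 24.0 |
| Friday's | 40.0 | 69.6 | 0.1 |
| Sunday's | 8.00 | 14.2 | 72.6 |
| Sunday's | 15.0 | 23.4 | 59.8 |
| Sunday's | 20.0 | 30.7 | 54.3 |
| Sunday's | 30.0 | 41.5 | 42.2 |
| Sunday's | 40.0 | 49.4 | 36.0 |

(readings scatter by 0.5 percentage points)

- as a solid, counted per litre of solution: solid substrate
- at the start none of the solid substrate is in solution

- north-west: doubling the solubility of the solid substrate, all else as stated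
- west: doubling the amount of partner, all else as stated
- south: doubling the dissolution coefficient of the solid substrate, all else as stated

- how much product there is at 1.0 h, in percent of the solid substrate charged
- the change that raises the amount of product at 1.0 h, in percent of the solid substrate charged most ("none" if none brings more than 2 percentage points) (north-west / west / south / none)
- amount of product at 1.0 h, in percent of the solid substrate charged, after north-west

Wednesday's run makes product at 0.234 M h⁻¹ between 8.00 min and 20.0 min, but at 0.0918 M h⁻¹ between 30.0 min and 40.0 min, with 24.8% still solid. Solid plus product falls short of the charge by 0.0942 M there and by 0.0876 M in Sunday's run, so the shortfall reads as saturated dissolved substrate and the slowing as partner being consumed. Rate against product then gives a pseudo-first-order constant of 2.38 h⁻¹ and reaches zero near 0.162 M of product, although Wednesday's partner charge is 0.23 M; less the impurity, it is 0.170 M.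

The flask therefore holds 0.390 M of usable partner, the charge less the protic impurity. That is more than its 0.30 M of solid substrate, the limiting reagent. The ledger for that substrate runs thus: 0.0942 M sits in solution, and product grows on the remaining partner until the solid ends at about 18.9 min, at 0.206 M of product. The dissolved entry then decays by second-order kinetics, with the constant above divided by 0.0942 M, leaving 0.0109 M at 1.0 h, so this reckoning closes at 96.4% product. Doubling the partner lifts usable partner to 0.840 M, 2.15 times its present value; north-west and south are not reckoned here.

The forecast, lower than this reckoning, gives 95%, west and 96.6% after north-west, holding that “Rates scale with partner”.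

The flask gives 95.0%; west is best, adding 5 percentage points, and north-west gives 96.4%.

    solid substrate ⇌ dissolved substrate, rate k1*(cs1 - [dissolved substrate]) while solid is left; crystals form when [dissolved substrate] > cs1 (solubility = 0.0990 M, k = 1.00 min⁻¹)
    dissolved substrate + partner → product (k = 0.380 M⁻¹ min⁻¹)
    partner + protic impurity → quenched reagent (k = 1.80 M⁻¹ min⁻¹)

This reckoning stood 1.4 points high. At 0.100 h the flask already holds 0.0590 M of quenched reagent, and at 0.101 h partner goes to product 18 times as fast as to quenched reagent; its 0.390 M of usable partner stands against 0.285 M of product at 1.0 h. The neighbour with 0.18 M of partner has 0.120 M usable, which is 40.0% of the solid substrate charged and makes partner the limiting reagent there. Its computed product at 1.0 h is 35.9%, with 6.9% of its partner charge left.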